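**The cap.** You cannot get more mono adduct from Wednesday's flask than its reagent pays for, since each mono adduct costs one reagent. So carry one quantity, the reagent budget: charged reagent as a percentage of charged solid substrate, here 80.0%. Reagent is the limiting reagent, with 8.00 mM charged against 0.010 M of solid substrate.

| flask | solid substrate | reagent | temperature | remark | time |
|---|---|---|---|---|---|
| Wednesday's | 0.010 M | 8 mM | 50 °C | the very flask that is asked about, followed so far |  |
| Saturday's | 0.015 M | 8 mM | 35 °C | run made earlier |  |
| flask | 0.010 M | 8.00 mM | 50 °C |  | 80 min |

| run | time / min | mono adduct / % | solid substrate / % |
|---|---|---|---|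
| Wednesday's | 3.00 | 15.8 | 50.6 |
| Wednesday's | 10.0 | 47.3 | 0.2 |
| Wednesday's | 15.0 | 52.4 | 0 |
| Wednesday's | 25.0 | 54.5 | 0 |
| Wednesday's | 40.0 | 54.9 | 0 |
| Wednesday's | 50.0 | 54.7 | 0.3 |
| Saturday's | 2.00 | 2.7 | 76.6 |
| Saturday's | 4.00 | 9.4 | 61.5 |
| Saturday's | 6.00 | 15.4 | 51.7 |
| Saturday's | 8.00 | 20.6 | 42.5 |
| Saturday's | 10.0 | 25.4 | 36.5 |
| Saturday's | 12.0 | 29.9 | 29.4 |

(readings scatter by 0.5 percentage points)

- delta: at 80 min raise the temperature by 25 K, then wait 25 min
- beta: at 80 min add reagent, 100% of the amount charged, then wait 25 min
- theta: change nothing and wait 25 min more
- eta: at 80 min take out 90% of the mono adduct then present, then wait 25 min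

- solid, in amounts per volume of the solution: solid substrate
- mono adduct that was removed still counts
- what was read earlier has a scatter of 0.5 percentage points, one standard deviation
- reactions considered so far: starting material + reagent -> mono adduct; starting material + reagent -> other mono adduct; reagent + mono adduct -> double product; reagent + other mono adduct -> double product; solid substrate <-> starting material
- at the start none of the solid substrate is in solution
- additions bring no volume worth counting

- mono adduct, in percent of the solid substrate first charged, at 80 min
- the option that brings most further mono adduct ("none" if no option brings more than 2 percentage points) (delta / beta / theta / eta / none)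
- mono adduct present, with what was taken out counted in, in percent of the solid substrate first charged, after delta
- mono adduct present, with what was taken out counted in, in percent of the solid substrate first charged, after theta

**Waiting.** In Wednesday's run the mono adduct climbs until about 25.0 min, then moves 0.2 percentage points by 50.0 min, less than the scatter of 0.5 points. That is the crossing: before it the mono adduct moves with the clock, after it the readings stand still within their scatter. Reagent still at work would move the reading, so I reckon with none at work after that. I put the flask at 54.9% at 80 min, and I expect theta to add nothing.

**Heat, removal.** The listed steps that make or use mono adduct each take reagent, and the solid substrate reads 0% at 40.0 min. So I expect delta to leave the mono adduct of this flask where it stands. Eta frees no reagent either, and I expect no gain from it.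

**More reagent.** Beta raises the budget; delta, theta and eta add no reagent. Of the present budget, 25 points did not end as mono adduct. If it went into double product, at two reagents each, that leaves 32.5% of starting material as my upper figure. The new reagent outnumbers this, so I reckon with a surplus of about 48 points that can turn on the mono adduct. I reckon gain and loss about cancel, and I expect no option to pass 2 points.

**The result.** The forecast gives 54.8% at the asked time, 54.8% after delta, 54.8% after theta and none as best, and calls beta “the only real candidate”. The flask gives 54.9%, then 54.9% after delta and 54.9% after theta. Beta changes the mono adduct by −4.2 points, so the best option is none.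

    starting material + reagent → mono adduct (k = 0.655 L mol⁻¹ s⁻¹, Ea = 39.0 kJ mol⁻¹)
    starting material + reagent → other mono adduct (k = 0.0608 L mol⁻¹ s⁻¹, Ea = 63.0 kJ mol⁻¹)
    reagent + mono adduct → double product (k = 0.115 L mol⁻¹ s⁻¹, Ea = 46.0 kJ mol⁻¹)
    reagent + other mono adduct → double product (k = 0.458 L mol⁻¹ s⁻¹, Ea = 63.0 kJ mol⁻¹)
    solid substrate ⇌ starting material, rate k5*(cs5 - [starting material]) while solid is left; crystals form when [starting material] > cs5 (solubility = 6.70 mM, k = 0.00585 s⁻¹)
    (constants at 50 °C)

**The balance.** In Wednesday's flask, mono adduct, other mono adduct and twice the double product add to 80.0% against the budget of 80.0%, with 0% of the reagent left. The neighbouring flask is the same one with 0.0020 M of reagent, so its budget is 20.0%, lower than Wednesday's. It ends with 0% of its reagent left, and the same sum gives 20.0%. Its mono adduct stands at 17.2%, which is 86.0% of its budget, against 68.6% in Wednesday's flask.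

(The numbers in the tables come from a simulation for substances that don't exist; noise was put on by code.)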